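**Retrosynthetic overview**
1. Target ⇒ global desilylation of a bis-silyl 1,3-diol ⇒ reductive removal of a chiral auxiliary (C9 C=O → CH2OH) from a syn-aldol imide.
2. Key disconnection C7–C8: Evans boron syn-aldol between an (S)-4-benzyl-3-(aryloxyacetyl)oxazolidinone (the sinapyl half) and TIPS-protected vanillin; it sets both stereocentres, syn = threo = (7R,8R).
3. Aryloxyacetyl imide ⇒ aryloxyacetic acid + auxiliary; acid ⇒ sinapyl alcohol (phenol O-alkylation with bromoacetate, TBS on the allylic OH) ⇒ syringaldehyde (Wittig, DIBAL-H).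
4. No ring is formed: both benzene rings (vanillin, syringaldehyde) and the oxazolidinone are bought; the oxazolidinone is released again in the reduction.

Assumptions: the SMILES is read as the (7R,8R)-threo isomer, which is (1R,2R) in propane-1,3-diol numbering; purchased reagents that leave atoms in a product carry numbers, stand under Reactants and are repeated under "Reagents that add atoms".

**Step 1**
Reactants: 1 syringaldehyde; 2 ethyl (triphenylphosphoranylidene)acetate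
Product: 3 ethyl (E)-3-(4-hydroxy-3,5-dimethoxyphenyl)prop-2-enoate (ethyl sinapate)
Conditions: 2 (1.3 equiv), toluene, 100 °C
Reagents that add atoms: ethyl (triphenylphosphoranylidene)acetate 2, CCOC(=O)C=P(c1ccccc1)(c1ccccc1)c1ccccc1
Why: Wittig olefination with a stabilised ylide tolerates the free phenol and gives the (E)-cinnamate selectively.

**Step 2**
Reactants: 3 ethyl sinapate
Product: 4 4-[(E)-3-hydroxyprop-1-enyl]-2,6-dimethoxyphenol (sinapyl alcohol)
Conditions: DIBAL-H (4.5 equiv), toluene, 0 °C; aq. Rochelle salt work-up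
Reagents that add atoms: none
Why: DIBAL-H ester reduction, in which the first equivalent is consumed by the phenol and the excess reduces the conjugated ester 1,2 to the allylic alcohol without touching the alkene.

**Step 3**
Reactants: 4 sinapyl alcohol; 5 methyl bromoacetate
Product: 6 methyl 2-{4-[(E)-3-hydroxyprop-1-enyl]-2,6-dimethoxyphenoxy}acetate
Conditions: 5 (1.1 equiv), K2CO3 (1.5 equiv), DMF, rt
Reagents that add atoms: methyl bromoacetate 5, COC(=O)CBr
Why: Williamson ether synthesis in which carbonate deprotonates only the phenol, so SN2 attack on the activated α-bromo ester is chemoselective over the allylic alcohol.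

**Step 4**
Reactants: 6 methyl 2-{4-[(E)-3-hydroxyprop-1-enyl]-2,6-dimethoxyphenoxy}acetate; 7 tert-butyldimethylsilyl chloride
Product: 8 methyl 2-{4-[(E)-3-(tert-butyldimethylsilyloxy)prop-1-enyl]-2,6-dimethoxyphenoxy}acetate
Conditions: TBSCl (1.2 equiv), imidazole (2.5 equiv), DMF, 0 °C → rt
Reagents that add atoms: tert-butyldimethylsilyl chloride 7, CC(C)(C)[Si](C)(C)Cl
Why: Silyl ether protection (TBSCl/imidazole) of the only free hydroxyl masks the allylic alcohol for the enolisation, aldol and hydride steps.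

**Step 5**
Reactants: 8 methyl 2-{4-[(E)-3-(tert-butyldimethylsilyloxy)prop-1-enyl]-2,6-dimethoxyphenoxy}acetate
Product: 9 2-{4-[(E)-3-(tert-butyldimethylsilyloxy)prop-1-enyl]-2,6-dimethoxyphenoxy}acetic acid
Conditions: LiOH·H2O (2 equiv), THF/H2O 3:1, 0 °C → rt; then 0.5 M HCl to pH 4 at 0 °C, EtOAc extraction
Reagents that add atoms: lithium hydroxide (aqueous), [Li+].[OH-]
Why: Ester saponification of the unhindered, α-oxygen-activated methyl ester is fast and leaves the TBS ether intact when the acidification is cold and brief.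

**Step 6**
Reactants: 9 2-{4-[(E)-3-(tert-butyldimethylsilyloxy)prop-1-enyl]-2,6-dimethoxyphenoxy}acetic acid; 10 (S)-4-benzyloxazolidin-2-one
Product: 12 (S)-4-benzyl-3-(2-{4-[(E)-3-(tert-butyldimethylsilyloxy)prop-1-enyl]-2,6-dimethoxyphenoxy}acetyl)oxazolidin-2-one, via mixed pivalic anhydride 11 (not isolated)
Conditions: PivCl (1.05 equiv), Et3N (2.5 equiv), THF, −20 °C; then LiCl (1.1 equiv), 10 (1.0 equiv), −20 °C → rt
Reagents that add atoms: (S)-4-benzyloxazolidin-2-one 10, O=C1N[C@@H](Cc2ccccc2)CO1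
Why: N-acylation of the Evans auxiliary through a mixed anhydride (LiCl/Et3N activation), in which the oxazolidinone attacks the less hindered aryloxyacetyl carbonyl and the (S) centre is bought.

**Step 7**
Reactants: 13 vanillin; 14 triisopropylsilyl chloride
Product: 15 3-methoxy-4-(triisopropylsilyloxy)benzaldehyde
Conditions: TIPSCl (1.1 equiv), imidazole (2.2 equiv), DMF, rt
Reagents that add atoms: triisopropylsilyl chloride 14, CC(C)[Si](Cl)(C(C)C)C(C)C
Why: Silyl ether protection of the phenol as a robust TIPS ether that survives Bu2BOTf, amine base and LiBH4 and is removed by fluoride at the end.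

**Step 8**
Reactants: 12 (S)-4-benzyl-3-(2-{4-[(E)-3-(tert-butyldimethylsilyloxy)prop-1-enyl]-2,6-dimethoxyphenoxy}acetyl)oxazolidin-2-one; 15 3-methoxy-4-(triisopropylsilyloxy)benzaldehyde
Product: 18 (S)-4-benzyl-3-[(2S,3R)-2-{4-[(E)-3-(tert-butyldimethylsilyloxy)prop-1-enyl]-2,6-dimethoxyphenoxy}-3-hydroxy-3-[3-methoxy-4-(triisopropylsilyloxy)phenyl]propanoyl]oxazolidin-2-one, via dibutylboron Z-enolate 16 (not isolated), via dibutylboron aldolate 17 (not isolated)
Conditions: Bu2BOTf (1.2 equiv), iPr2NEt (1.4 equiv), CH2Cl2, −78 → 0 °C; then 15 (1.2 equiv), −78 → 0 °C; pH 7 buffer, MeOH, 30% H2O2, 0 °C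
Reagents that add atoms: none
Why: Evans syn-aldol reaction in which the (Z)-boron enolate reacts through a closed Zimmerman–Traxler chair on the face remote from the benzyl group of the (S)-auxiliary, setting C8 (2S in the imide) and C7 (3R) in the syn (threo) relationship in one step.

**Step 9**
Reactants: 18 the syn-aldol imide
Product: 19 (1R,2R)-2-{4-[(E)-3-(tert-butyldimethylsilyloxy)prop-1-enyl]-2,6-dimethoxyphenoxy}-1-[3-methoxy-4-(triisopropylsilyloxy)phenyl]propane-1,3-diol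
Conditions: LiBH4 (2.5 equiv), H2O (1.1 equiv), THF, 0 °C; aqueous work-up
Reagents that add atoms: none
Why: Reductive removal of the chiral auxiliary, in which borohydride attacks the activated exocyclic imide carbonyl to give the C9 primary alcohol and returns 10 without touching the stereocentres, silyl ethers or alkene.

**Step 10**
Reactants: 19 the bis-silyl diol
Product: 20 (1R,2R)-1-(4-hydroxy-3-methoxyphenyl)-2-{4-[(E)-3-hydroxyprop-1-enyl]-2,6-dimethoxyphenoxy}propane-1,3-diol (target)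
Conditions: TBAF (3 equiv), AcOH (3 equiv), THF, 0 °C → rt
Reagents that add atoms: none
Why: Fluoride-mediated desilylation removes the aryl TIPS and allylic TBS ethers together, and the AcOH buffer keeps the phenol protonated so that no quinone methide forms and C7 is not epimerised.

**Compound list**
1 | syringaldehyde (4-hydroxy-3,5-dimethoxybenzaldehyde) | COc1cc(C=O)cc(OC)c1O | starting material
2 | ethyl (triphenylphosphoranylidene)acetate | CCOC(=O)C=P(c1ccccc1)(c1ccccc1)c1ccccc1 | starting material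
3 | ethyl (E)-3-(4-hydroxy-3,5-dimethoxyphenyl)prop-2-enoate | CCOC(=O)/C=C/c1cc(OC)c(O)c(OC)c1 | intermediate
4 | 4-[(E)-3-hydroxyprop-1-enyl]-2,6-dimethoxyphenol (sinapyl alcohol) | COc1cc(/C=C/CO)cc(OC)c1O | intermediate
5 | methyl bromoacetate | COC(=O)CBr | starting material
6 | methyl 2-{4-[(E)-3-hydroxyprop-1-enyl]-2,6-dimethoxyphenoxy}acetate | COC(=O)COc1c(OC)cc(/C=C/CO)cc1OC | intermediate
7 | tert-butyldimethylsilyl chloride | CC(C)(C)[Si](C)(C)Cl | starting material
8 | methyl 2-{4-[(E)-3-(tert-butyldimethylsilyloxy)prop-1-enyl]-2,6-dimethoxyphenoxy}acetate | COC(=O)COc1c(OC)cc(/C=C/CO[Si](C)(C)C(C)(C)C)cc1OC | intermediate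
9 | 2-{4-[(E)-3-(tert-butyldimethylsilyloxy)prop-1-enyl]-2,6-dimethoxyphenoxy}acetic acid | OC(=O)COc1c(OC)cc(/C=C/CO[Si](C)(C)C(C)(C)C)cc1OC | intermediate
10 | (S)-4-benzyloxazolidin-2-one | O=C1N[C@@H](Cc2ccccc2)CO1 | starting material
11 | mixed pivalic anhydride of acid 9 | CC(C)(C)C(=O)OC(=O)COc1c(OC)cc(/C=C/CO[Si](C)(C)C(C)(C)C)cc1OC | intermediate (not isolated)
12 | (S)-4-benzyl-3-(2-{4-[(E)-3-(tert-butyldimethylsilyloxy)prop-1-enyl]-2,6-dimethoxyphenoxy}acetyl)oxazolidin-2-one | O=C(COc1c(OC)cc(/C=C/CO[Si](C)(C)C(C)(C)C)cc1OC)N1C(=O)OC[C@@H]1Cc1ccccc1 | intermediate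
13 | vanillin (4-hydroxy-3-methoxybenzaldehyde) | COc1cc(C=O)ccc1O | starting material
14 | triisopropylsilyl chloride | CC(C)[Si](Cl)(C(C)C)C(C)C | starting material
15 | 3-methoxy-4-(triisopropylsilyloxy)benzaldehyde | COc1cc(C=O)ccc1O[Si](C(C)C)(C(C)C)C(C)C | intermediate
16 | dibutylboron (Z)-enolate of imide 12 (O–B and O–aryl cis) | CCCCB(CCCC)O/C(=C\Oc1c(OC)cc(/C=C/CO[Si](C)(C)C(C)(C)C)cc1OC)N1C(=O)OC[C@@H]1Cc1ccccc1 | intermediate (not isolated)
17 | dibutylboron aldolate, (2S,3R), O–BBu2 on the C7 oxygen | COc1cc([C@@H](OB(CCCC)CCCC)[C@@H](C(=O)N2C(=O)OC[C@@H]2Cc2ccccc2)Oc2c(OC)cc(/C=C/CO[Si](C)(C)C(C)(C)C)cc2OC)ccc1O[Si](C(C)C)(C(C)C)C(C)C | intermediate (not isolated)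
18 | (S)-4-benzyl-3-[(2S,3R)-2-{4-[(E)-3-(tert-butyldimethylsilyloxy)prop-1-enyl]-2,6-dimethoxyphenoxy}-3-hydroxy-3-[3-methoxy-4-(triisopropylsilyloxy)phenyl]propanoyl]oxazolidin-2-one | COc1cc([C@@H](O)[C@@H](C(=O)N2C(=O)OC[C@@H]2Cc2ccccc2)Oc2c(OC)cc(/C=C/CO[Si](C)(C)C(C)(C)C)cc2OC)ccc1O[Si](C(C)C)(C(C)C)C(C)C | intermediate
19 | (1R,2R)-2-{4-[(E)-3-(tert-butyldimethylsilyloxy)prop-1-enyl]-2,6-dimethoxyphenoxy}-1-[3-methoxy-4-(triisopropylsilyloxy)phenyl]propane-1,3-diol | COc1cc([C@@H](O)[C@@H](CO)Oc2c(OC)cc(/C=C/CO[Si](C)(C)C(C)(C)C)cc2OC)ccc1O[Si](C(C)C)(C(C)C)C(C)C | intermediate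
20 | (1R,2R)-1-(4-hydroxy-3-methoxyphenyl)-2-{4-[(E)-3-hydroxyprop-1-enyl]-2,6-dimethoxyphenoxy}propane-1,3-diol | COc1cc([C@@H](O)[C@@H](CO)Oc2c(OC)cc(/C=C/CO)cc2OC)ccc1O | target

**Totals**
Total step count: 10. Longest linear sequence: 9 steps (steps 1–6 and 8–10 from syringaldehyde); step 7 is a one-step branch.

**Three steps most likely to fail**

Step 8 (boron aldol). The electron-rich cinnamyl silyl ether may not tolerate Bu2BOTf, and the hindered 2,6-dimethoxyphenoxy enolate may convert poorly. The fallback carries the side chain through the aldol as the electron-poor cinnamate ester, which has no ionisable allylic C–O bond, and reduces it afterwards. It sets out from 3 (with 10 and 15) and comes back to the route at 20. Compound 3 is O-alkylated with tert-butyl bromoacetate (K2CO3, DMF) to ethyl (E)-3-[4-(2-tert-butoxy-2-oxoethoxy)-3,5-dimethoxyphenyl]prop-2-enoate F1. TFA/CH2Cl2 then cleaves the tert-butyl ester to 2-{4-[(E)-3-ethoxy-3-oxoprop-1-enyl]-2,6-dimethoxyphenoxy}acetic acid F2. PivCl/Et3N gives the mixed pivalic anhydride of this acid F3, which acylates 10 (LiCl) to ethyl (E)-3-(4-{2-[(S)-4-benzyl-2-oxooxazolidin-3-yl]-2-oxoethoxy}-3,5-dimethoxyphenyl)prop-2-enoate F4. Bu2BOTf/iPr2NEt converts it into the dibutylboron (Z)-enolate F5, which adds to 15 to give the dibutylboron aldolate F6. Oxidative work-up gives (S)-4-benzyl-3-[(2S,3R)-2-{4-[(E)-3-ethoxy-3-oxoprop-1-enyl]-2,6-dimethoxyphenoxy}-3-hydroxy-3-[3-methoxy-4-(triisopropylsilyloxy)phenyl]propanoyl]oxazolidin-2-one F7. NaBH4 in THF/H2O removes the auxiliary without touching the cinnamate and gives ethyl (E)-3-(4-{[(1R,2R)-1,3-dihydroxy-1-[3-methoxy-4-(triisopropylsilyloxy)phenyl]propan-2-yl]oxy}-3,5-dimethoxyphenyl)prop-2-enoate F8. DIBAL-H (excess, CH2Cl2, −78 → 0 °C) reduces the ester to (1R,2R)-2-{4-[(E)-3-hydroxyprop-1-enyl]-2,6-dimethoxyphenoxy}-1-[3-methoxy-4-(triisopropylsilyloxy)phenyl]propane-1,3-diol F9, and TBAF/AcOH removes the TIPS group to give 20.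

Step 2 (DIBAL-H reduction to free sinapyl alcohol 4). The product is acid- and air-sensitive and is easily lost in the aluminium work-up. The fallback never makes the free phenolic cinnamyl alcohol and builds the C3 chain on the already O-alkylated ring by a two-carbon aldehyde homologation. It sets out from 1 and 5 and comes back to the route at 6. K2CO3/DMF alkylation of 1 with 5 gives methyl 2-(4-formyl-2,6-dimethoxyphenoxy)acetate F10. Wittig reaction with (triphenylphosphoranylidene)acetaldehyde (toluene, 80 °C) gives methyl 2-{2,6-dimethoxy-4-[(E)-3-oxoprop-1-enyl]phenoxy}acetate F11. Luche reduction (NaBH4, CeCl3·7H2O, MeOH, −20 °C) reduces only the aldehyde, 1,2, to give 6.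

Step 10 (global desilylation). The unprotected product is a polar p-hydroxybenzyl/cinnamyl alcohol that is sensitive to acid and base and hard to free from tetrabutylammonium salts. The fallback captures and releases it as the peracetate. It sets out from 19 and comes back to the route at 20. After the TBAF/AcOH treatment the crude is acetylated in the same flask (Ac2O, pyridine, cat. DMAP) to (1R,2R)-1-(4-acetoxy-3-methoxyphenyl)-2-{4-[(E)-3-acetoxyprop-1-enyl]-2,6-dimethoxyphenoxy}propane-1,3-diyl diacetate F12. This is non-polar, chromatographs cleanly and lets the threo purity be checked. Zemplén transesterification (cat. NaOMe, MeOH, 0 °C, neutralised with weak-acid resin) then releases 20 with only a volatile by-product.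

**Further compounds**
F1 | step 8 | ethyl (E)-3-[4-(2-tert-butoxy-2-oxoethoxy)-3,5-dimethoxyphenyl]prop-2-enoate | CCOC(=O)/C=C/c1cc(OC)c(OCC(=O)OC(C)(C)C)c(OC)c1
F2 | step 8 | 2-{4-[(E)-3-ethoxy-3-oxoprop-1-enyl]-2,6-dimethoxyphenoxy}acetic acid | CCOC(=O)/C=C/c1cc(OC)c(OCC(=O)O)c(OC)c1
F3 | step 8 | mixed pivalic anhydride of acid F2 | CCOC(=O)/C=C/c1cc(OC)c(OCC(=O)OC(=O)C(C)(C)C)c(OC)c1
F4 | step 8 | ethyl (E)-3-(4-{2-[(S)-4-benzyl-2-oxooxazolidin-3-yl]-2-oxoethoxy}-3,5-dimethoxyphenyl)prop-2-enoate | CCOC(=O)/C=C/c1cc(OC)c(OCC(=O)N2C(=O)OC[C@@H]2Cc2ccccc2)c(OC)c1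
F5 | step 8 | dibutylboron (Z)-enolate of imide F4 | CCCCB(CCCC)O/C(=C\Oc1c(OC)cc(/C=C/C(=O)OCC)cc1OC)N1C(=O)OC[C@@H]1Cc1ccccc1
F6 | step 8 | dibutylboron aldolate, (2S,3R), leading to F7 | COc1cc([C@@H](OB(CCCC)CCCC)[C@@H](C(=O)N2C(=O)OC[C@@H]2Cc2ccccc2)Oc2c(OC)cc(/C=C/C(=O)OCC)cc2OC)ccc1O[Si](C(C)C)(C(C)C)C(C)C
F7 | step 8 | (S)-4-benzyl-3-[(2S,3R)-2-{4-[(E)-3-ethoxy-3-oxoprop-1-enyl]-2,6-dimethoxyphenoxy}-3-hydroxy-3-[3-methoxy-4-(triisopropylsilyloxy)phenyl]propanoyl]oxazolidin-2-one | COc1cc([C@@H](O)[C@@H](C(=O)N2C(=O)OC[C@@H]2Cc2ccccc2)Oc2c(OC)cc(/C=C/C(=O)OCC)cc2OC)ccc1O[Si](C(C)C)(C(C)C)C(C)C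
F8 | step 8 | ethyl (E)-3-(4-{[(1R,2R)-1,3-dihydroxy-1-[3-methoxy-4-(triisopropylsilyloxy)phenyl]propan-2-yl]oxy}-3,5-dimethoxyphenyl)prop-2-enoate | COc1cc([C@@H](O)[C@@H](CO)Oc2c(OC)cc(/C=C/C(=O)OCC)cc2OC)ccc1O[Si](C(C)C)(C(C)C)C(C)C
F9 | step 8 | (1R,2R)-2-{4-[(E)-3-hydroxyprop-1-enyl]-2,6-dimethoxyphenoxy}-1-[3-methoxy-4-(triisopropylsilyloxy)phenyl]propane-1,3-diol | COc1cc([C@@H](O)[C@@H](CO)Oc2c(OC)cc(/C=C/CO)cc2OC)ccc1O[Si](C(C)C)(C(C)C)C(C)C
F10 | step 2 | methyl 2-(4-formyl-2,6-dimethoxyphenoxy)acetate | COC(=O)COc1c(OC)cc(C=O)cc1OC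
F11 | step 2 | methyl 2-{2,6-dimethoxy-4-[(E)-3-oxoprop-1-enyl]phenoxy}acetate | COC(=O)COc1c(OC)cc(/C=C/C=O)cc1OC
F12 | step 10 | (1R,2R)-1-(4-acetoxy-3-methoxyphenyl)-2-{4-[(E)-3-acetoxyprop-1-enyl]-2,6-dimethoxyphenoxy}propane-1,3-diyl diacetate | COc1cc([C@@H](OC(C)=O)[C@@H](COC(C)=O)Oc2c(OC)cc(/C=C/COC(C)=O)cc2OC)ccc1OC(C)=O
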